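**Plan**
- Retrosynthesis: the coumarin C3=C4 and lactone C2–O1 bonds are cut first (Knoevenagel–lactonisation) to give salicylaldehyde lactol 12 and pyranone acetate 20; in 20 the ring bonds C5=C6 and C2–C3 are then cut together.
- Enabling feature: the ring oxygen O1 of the dihydropyranone joins the enol-ether carbon C6 and the methyl-bearing carbon C2, so C6–O1–C2 is an ester in disguise (vinyl ester 15: acyl carbon = C6, vinyl CH = C2), and C3–C4(=O)–C5 is the chloroacetonyl phosphorane 18.
- Forward, arene fragment: 2,6-dimethoxytoluene is taken through C–H borylation/bromination, ortho-lithiation/methylation, epoxide opening, oxidation/reduction, oxa-Pictet–Spengler closure and demethylation to 12.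
- Forward, pyranone and end game: 20 is made in one flask by nickel-hydride hydroalkylation and intramolecular Wittig closure (formal [3+3]); the coumarin ring is closed last with no added protecting-group steps.
- Stereochemistry: the benzylic centre comes from (2R,3R)-2,3-epoxybutane (inversion), the carbinol centre from Felkin–Anh reduction of ketone 9, and pyranone C2 from the chiral nickel catalyst.

Key step: step 10

Remark: 12 is written as its lactol; it is taken to react through the hydroxy aldehyde with which it is in ring-chain equilibrium.

**Step 1**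
Reactants: 1 2,6-dimethoxytoluene
Product: 3 5-bromo-1,3-dimethoxy-2-methylbenzene, via aryl pinacol boronate 2 (not isolated)
Conditions: [Ir(OMe)(cod)]2 (1.5 mol%), 4,4'-di-tert-butyl-2,2'-bipyridine (3 mol%), B2pin2 (1.0 equiv), THF, 80 °C; then CuBr2 (3 equiv), MeOH/H2O 1:1, 80 °C
Reagents that add atoms: copper dibromide, Br[Cu]Br
Why: Iridium-catalysed C–H borylation is governed by sterics and should take the only ring C–H of 1 without an ortho substituent (para to the methyl group), and CuBr2 then turns the C–B bond into C–Br in the same pot (one-pot borylation/halodeboronation).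

**Step 2**
Reactants: 3 5-bromo-1,3-dimethoxy-2-methylbenzene
Product: 5 1-bromo-3,5-dimethoxy-2,4-dimethylbenzene, via aryllithium 4 (not isolated)
Conditions: LDA (1.1 equiv), THF, −78 °C, 30 min; MeI (1.5 equiv), −78 °C to rt
Reagents that add atoms: iodomethane, CI
Why: Directed ortho-lithiation removes one of the two equivalent ring protons of 3 that lie between Br and OMe, and the aryllithium is C-methylated at −78 °C before loss of bromide to an aryne can compete.

**Step 3**
Reactants: 5 1-bromo-3,5-dimethoxy-2,4-dimethylbenzene; 6 (2R,3R)-2,3-epoxybutane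
Product: 8 (2R,3R)-3-(3,5-dimethoxy-2,4-dimethylphenyl)butan-2-ol, via arylmagnesium bromide 7 (not isolated)
Conditions: Mg, THF, 50 °C; then CuI (10 mol%), 6 (1.5 equiv), −30 to 0 °C; then H2O (pH 7 buffer)
Reagents that add atoms: none
Why: Copper-catalysed opening of the strained epoxide by the aryl Grignard reagent is an SN2 process with inversion at the attacked carbon, so the C2-symmetric (2R,3R) epoxide (both carbons equivalent) should give the (2R,3R) alcohol with the benzylic centre already R.

**Step 4**
Reactants: 8 (2R,3R)-3-(3,5-dimethoxy-2,4-dimethylphenyl)butan-2-ol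
Product: 9 (3R)-3-(3,5-dimethoxy-2,4-dimethylphenyl)butan-2-one
Conditions: Dess–Martin periodinane (1.3 equiv), NaHCO3, CH2Cl2, 0 °C to rt
Reagents that add atoms: none
Why: Dess–Martin oxidation under buffered, non-basic conditions should give the methyl ketone without enolising the alpha-aryl stereocentre, which keeps its R configuration.

**Step 5**
Reactants: 9 (3R)-3-(3,5-dimethoxy-2,4-dimethylphenyl)butan-2-one
Product: 10 (2S,3R)-3-(3,5-dimethoxy-2,4-dimethylphenyl)butan-2-ol
Conditions: LiBH(s-Bu)3 (L-Selectride, 1.3 equiv), THF, −78 °C; then H2O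
Reagents that add atoms: none
Why: Felkin–Anh controlled reduction, in which the bulky hydride attacks anti to the aryl group and past the alpha hydrogen, should give the (2S,3R) alcohol, i.e. net inversion of the carbinol centre of 8.

**Step 6**
Reactants: 10 (2S,3R)-3-(3,5-dimethoxy-2,4-dimethylphenyl)butan-2-ol
Product: 11 (3S,4R)-1-ethoxy-6,8-dimethoxy-3,4,5,7-tetramethylisochromane (both C1 epimers)
Conditions: HC(OEt)3 (3 equiv), BF3·OEt2 (0.2 equiv), CH2Cl2, 0 °C to rt
Reagents that add atoms: triethyl orthoformate, CCOC(OCC)OCC
Why: Oxa-Pictet–Spengler cyclisation, in which the alcohol and the orthoformate form a dialkoxycarbenium ion that attacks the only free ring carbon in a six-membered closure, installs the future aldehyde carbon at the acetal level without touching either stereocentre.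

**Step 7**
Reactants: 11 (3S,4R)-1-ethoxy-6,8-dimethoxy-3,4,5,7-tetramethylisochromane
Product: 12 (3S,4R)-3,4,5,7-tetramethylisochromane-1,6,8-triol (lactol of 2,4-dihydroxy-6-[(2R,3S)-3-hydroxybutan-2-yl]-3,5-dimethylbenzaldehyde)
Conditions: BBr3 (4 equiv), CH2Cl2, −78 to 0 °C; then H2O, NaHCO3
Reagents that add atoms: water, O
Why: Lewis-acid ether cleavage by BBr3 should remove both aryl methyl ethers and ionise the ethyl acetal, while the ring oxygen is spared because it is part of the stabilised oxocarbenium (quinone methide) ion, and water returns the lactol with both stereocentres unchanged.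

**Step 8**
Reactants: 13 ethyl hydrogen malonate; 14 vinyl acetate
Product: 15 ethyl vinyl malonate
Conditions: Pd(OAc)2 (5 mol%), KOH (10 mol%), vinyl acetate (solvent), rt
Reagents that add atoms: none
Why: Palladium-catalysed transvinylation (vinyl interchange) of a carboxylic acid with vinyl acetate runs at room temperature, which should avoid decarboxylation of the malonic half ester.

**Step 9**
Reactants: 16 1,3-dichloropropan-2-one
Product: 18 1-chloro-3-(triphenylphosphoranylidene)propan-2-one, via phosphonium chloride 17 (not isolated)
Conditions: PPh3 (1.0 equiv), THF, reflux; then Na2CO3, MeOH/H2O, rt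
Reagents that add atoms: triphenylphosphine, c1ccc(cc1)P(c1ccccc1)c1ccccc1
Why: SN2 alkylation of PPh3 by one C–Cl bond of the symmetrical dichloroketone and deprotonation of the salt by mild base is the standard synthesis of a keto-stabilised phosphorane, and the second C–Cl bond should survive because such an ylide is a poor nucleophile.

**Step 10**
Reactants: 15 ethyl vinyl malonate; 18 1-chloro-3-(triphenylphosphoranylidene)propan-2-one
Product: 20 ethyl 2-[(2R)-2-methyl-4-oxo-3,4-dihydro-2H-pyran-6-yl]acetate, via ester ylide 19 (not isolated)
Conditions: NiBr2·glyme (10 mol%), 2,2'-(propane-2,2-diyl)bis(4-phenyl-4,5-dihydrooxazole) (12 mol%, the antipode that gives the R ester), (MeO)2MeSiH (2 equiv), KF (2 equiv), NaI (0.2 equiv), DMAc/t-BuOH, 0 °C to rt; then air, toluene, 90 °C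
Reagents that add atoms: none
Why: Proposed new method: a nickel hydride formed from NiBr2, the silane and fluoride should insert the vinyl group of 15 with nickel on the oxygen-bearing carbon (five-membered chelate to the ester carbonyl), the chloroketone end of 18 should be taken up by halogen abstraction and radical capture at nickel, and reductive elimination should form the C2–C3 bond to give 19; on heating, the ylide carbon of 19 should add to the carbonyl of that same ester and the oxaphosphetane should lose Ph3PO to form the C5=C6 enol-ether double bond of 20, so both ring bonds arise in one flask from two simple pieces (formal [3+3] annulation). The closest known reaction types are the nickel-hydride-catalysed enantioselective branched hydroalkylation of enol esters and enamides with alkyl halides (alpha-halo carbonyl partners are known in related nickel-hydride couplings) and the intramolecular Wittig olefination of ester carbonyls used to close chromones and tetronates. The six-membered ring closes by 6-exo-trig attack of C5 on the ester C=O followed by cycloreversion. The only new stereocentre, pyranone C2, is set under catalyst control by the chiral bis(oxazoline) ligand in the C–C bond-forming step; the ligand antipode is fixed in a trial run with vinyl benzoate. The step needs branched regioselectivity (secured by ester chelation of the alkylnickel), use of the C–Cl bond without loss of the ylide (secured by the low basicity and nucleophilicity of the keto-stabilised ylide), and closure on the near ester carbonyl and not on the ethyl ester (secured by ring size, six against eight).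

**Step 11**
Reactants: 12 (3S,4R)-3,4,5,7-tetramethylisochromane-1,6,8-triol; 20 ethyl 2-[(2R)-2-methyl-4-oxo-3,4-dihydro-2H-pyran-6-yl]acetate
Product: 21 7-hydroxy-5-[(2R,3S)-3-hydroxybutan-2-yl]-6,8-dimethyl-3-[(2R)-2-methyl-4-oxo-3,4-dihydro-2H-pyran-6-yl]-2H-chromen-2-one
Conditions: piperidine (0.2 equiv), AcOH (0.2 equiv), EtOH, 60 °C
Reagents that add atoms: none
Why: Knoevenagel condensation of the doubly activated methylene of 20 (ester and vinylogous ketone) with the aldehyde form of 12, then lactonisation by the ortho phenol, is the Knoevenagel coumarin synthesis; only the ortho hydroxyl can lactonise and the mild amine salt should leave all three stereocentres untouched.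

**Compound list**
1 | 2,6-dimethoxytoluene | COc1cccc(OC)c1C | starting material
2 | 2-(3,5-dimethoxy-4-methylphenyl)-4,4,5,5-tetramethyl-1,3,2-dioxaborolane (not isolated) | COc1cc(cc(OC)c1C)B1OC(C)(C)C(C)(C)O1 | intermediate
3 | 5-bromo-1,3-dimethoxy-2-methylbenzene | COc1cc(Br)cc(OC)c1C | intermediate
4 | (6-bromo-2,4-dimethoxy-3-methylphenyl)lithium (not isolated) | [Li]c1c(Br)cc(OC)c(C)c1OC | intermediate
5 | 1-bromo-3,5-dimethoxy-2,4-dimethylbenzene | COc1cc(Br)c(C)c(OC)c1C | intermediate
6 | (2R,3R)-2,3-epoxybutane ((2R,3R)-2,3-dimethyloxirane) | C[C@H]1O[C@@H]1C | starting material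
7 | (3,5-dimethoxy-2,4-dimethylphenyl)magnesium bromide (not isolated) | COc1cc([Mg]Br)c(C)c(OC)c1C | intermediate
8 | (2R,3R)-3-(3,5-dimethoxy-2,4-dimethylphenyl)butan-2-ol | COc1cc([C@@H](C)[C@@H](C)O)c(C)c(OC)c1C | intermediate
9 | (3R)-3-(3,5-dimethoxy-2,4-dimethylphenyl)butan-2-one | COc1cc([C@@H](C)C(C)=O)c(C)c(OC)c1C | intermediate
10 | (2S,3R)-3-(3,5-dimethoxy-2,4-dimethylphenyl)butan-2-ol | COc1cc([C@@H](C)[C@H](C)O)c(C)c(OC)c1C | intermediate
11 | (3S,4R)-1-ethoxy-6,8-dimethoxy-3,4,5,7-tetramethylisochromane (both C1 epimers) | CCOC1O[C@@H](C)[C@H](C)c2c(C)c(OC)c(C)c(OC)c12 | intermediate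
12 | (3S,4R)-3,4,5,7-tetramethylisochromane-1,6,8-triol (lactol, both C1 epimers; ring tautomer of 2,4-dihydroxy-6-[(2R,3S)-3-hydroxybutan-2-yl]-3,5-dimethylbenzaldehyde) | OC1O[C@@H](C)[C@H](C)c2c(C)c(O)c(C)c(O)c12 | intermediate
13 | ethyl hydrogen malonate (3-ethoxy-3-oxopropanoic acid) | CCOC(=O)CC(=O)O | starting material
14 | vinyl acetate | CC(=O)OC=C | starting material
15 | ethyl vinyl malonate (1-ethenyl 3-ethyl propanedioate) | CCOC(=O)CC(=O)OC=C | intermediate
16 | 1,3-dichloropropan-2-one | ClCC(=O)CCl | starting material
17 | (3-chloro-2-oxopropyl)triphenylphosphonium chloride (not isolated) | [Cl-].ClCC(=O)C[P+](c1ccccc1)(c1ccccc1)c1ccccc1 | intermediate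
18 | 1-chloro-3-(triphenylphosphoranylidene)propan-2-one | ClCC(=O)C=P(c1ccccc1)(c1ccccc1)c1ccccc1 | intermediate
19 | 1-ethyl 3-[(2R)-4-oxo-5-(triphenylphosphoranylidene)pentan-2-yl] propanedioate (not isolated) | CCOC(=O)CC(=O)O[C@H](C)CC(=O)C=P(c1ccccc1)(c1ccccc1)c1ccccc1 | intermediate
20 | ethyl 2-[(2R)-2-methyl-4-oxo-3,4-dihydro-2H-pyran-6-yl]acetate | CCOC(=O)CC1=CC(=O)C[C@@H](C)O1 | intermediate
21 | 7-hydroxy-5-[(2R,3S)-3-hydroxybutan-2-yl]-6,8-dimethyl-3-[(2R)-2-methyl-4-oxo-3,4-dihydro-2H-pyran-6-yl]-2H-chromen-2-one | Cc1c(O)c(C)c2oc(=O)c(C3=CC(=O)C[C@@H](C)O3)cc2c1[C@@H](C)[C@H](C)O | target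

Total step count: 11 steps. Longest linear sequence: 8 steps (steps 1 to 7, then step 11).

**Steps most likely to fail**

Step 10 (Proposed new method). The acidic malonate methylene of 15, 19 or 20 may be alkylated by the chloroketone under the fluoride base. The C–Cl bond of 18 may be reduced without coupling. Facial selectivity in the nickel step may be poor, and the enone of 20 may be reduced during the thermal stage. The fallback uses known chemistry, sets out from 15 and comes back at 19 and then 20. Commercial ethyl (R)-3-hydroxybutanoate is treated with Ph3P=CH2 (from Ph3PCH3Br and n-BuLi, 3 equiv, THF, −78 °C to rt); acylation of the methylene ylide by the ester should give (4R)-4-hydroxy-1-(triphenylphosphoranylidene)pentan-2-one F1. F1 is then O-acylated with vinyl ester 15 under lipase catalysis (immobilised Candida antarctica lipase B, MTBE, 40 °C). The R alcohol is the fast-reacting enantiomer for this enzyme and acetaldehyde leaves irreversibly, so 19 should result without C-acylation of the ylide. 19 is closed by the intramolecular Wittig reaction (toluene, 90 °C) to 20.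

Step 11. The amine catalyst may open the dihydropyranone at its enol-ether carbon, retro-oxa-Michael opening may epimerise pyranone C2, and condensation with the hindered lactol may be slow. The fallback sets out from 12 and 20 and comes back at 21. Under acid (TFA, CH2Cl2, rt) 12 loses water to its oxocarbenium (quinone methide) ion and the enol of 20 adds to C1. This is the way lactols of this type take up carbon nucleophiles, and it should give ethyl 2-[(3S,4R)-6,8-dihydroxy-3,4,5,7-tetramethylisochroman-1-yl]-2-[(2R)-2-methyl-4-oxo-3,4-dihydro-2H-pyran-6-yl]acetate F2. Mild base (Et3N, MeCN, 40 °C) then effects E1cB opening of the C1–O bond and lactonisation by the phenol to give 21.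

Step 3. Opening of the internal epoxide by the ortho-substituted aryl nucleophile may be slow, with halohydrin formation by magnesium bromide as the competing process. The fallback sets out from 5 (through 7) and comes back at 9. Commercial methyl (R)-lactate is converted with Tf2O and 2,6-lutidine (CH2Cl2, −78 °C) into methyl (2R)-2-{[(trifluoromethyl)sulfonyl]oxy}propanoate F3. Grignard reagent 7 with ZnCl2 (THF, 0 °C) displaces the triflate with inversion, as in the known synthesis of 2-arylpropanoates, to give methyl (2R)-2-(3,5-dimethoxy-2,4-dimethylphenyl)propanoate F4. MeNH(OMe)·HCl and i-PrMgCl (THF, −20 °C) give (2R)-2-(3,5-dimethoxy-2,4-dimethylphenyl)-N-methoxy-N-methylpropanamide F5. MeMgBr (THF, 0 °C) then gives ketone 9, which enters step 5.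

**Further compounds**
F1 | step 10 | (4R)-4-hydroxy-1-(triphenylphosphoranylidene)pentan-2-one | C[C@@H](O)CC(=O)C=P(c1ccccc1)(c1ccccc1)c1ccccc1
F2 | step 11 | ethyl 2-[(3S,4R)-6,8-dihydroxy-3,4,5,7-tetramethylisochroman-1-yl]-2-[(2R)-2-methyl-4-oxo-3,4-dihydro-2H-pyran-6-yl]acetate | CCOC(=O)C(C1O[C@@H](C)[C@H](C)c2c(C)c(O)c(C)c(O)c12)C3=CC(=O)C[C@@H](C)O3
F3 | step 3 | methyl (2R)-2-{[(trifluoromethyl)sulfonyl]oxy}propanoate | COC(=O)[C@@H](C)OS(=O)(=O)C(F)(F)F
F4 | step 3 | methyl (2R)-2-(3,5-dimethoxy-2,4-dimethylphenyl)propanoate | COc1cc([C@@H](C)C(=O)OC)c(C)c(OC)c1C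
F5 | step 3 | (2R)-2-(3,5-dimethoxy-2,4-dimethylphenyl)-N-methoxy-N-methylpropanamide | COc1cc([C@@H](C)C(=O)N(C)OC)c(C)c(OC)c1C
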